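Cuts: (i) in the cyclohexadienone ring, C(=O)–C(CH3) and C(OMe)–CMe2, a retro-[4+2] that releases the MeO–C=C–CH3 edge as 1-methoxypropyne; (ii) in the dihydropyran, O–C4 and C15–C1′ (retro-hetero-Diels–Alder); (iii) in ring A, C5–C6 and C1–C2.
Enabling feature: the remaining arc O=C–C(pyran)=C(pyran, O-bearing)–CMe2 of the dienone ring is a vinylketene. Both of its C=C bonds are exocyclic to the dihydropyran ring (locked s-cis; acyl carbon δ+, CMe2 δ− as enol-ether β-carbon). It is stored as a cyclobutenone fused to the pyran, a temporary ring whose strain drives the last step.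
Forward order: ring B is bought as (−)-menthone → ring A (axial hydrazone alkylation, intramolecular Hosomi–Sakurai reaction, dehydration) → dihydropyran plus the temporary four-ring (Knoevenagel/hetero-Diels–Alder with 2,2-dimethylcyclobutane-1,3-dione and isobutyraldehyde) → six-membered carbocycle last, by two-carbon ring expansion.
Stereochemistry: C7 and C10 come from (−)-menthone, whose ten carbons are ring B with both alkyl groups. C1 comes from stereoelectronically axial alkylation. C4 and C1′ come from the face (anti to the axial C7 isopropyl, pseudo-axial C–O bond) and the endo mode of the cycloaddition. The last step creates no stereocentre.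

Key step: step 12

Remark: cadinane numbering (C1–C15) is used for the sesquiterpene half and C1′ for the pyran CH(iPr). 1-Methoxypropyne is not assumed to be purchasable and is made in step 11.

Step 1
Reactants: 1 3-methylbut-3-en-1-ol
Product: 4 3-[(trimethylsilyl)methyl]but-3-en-1-ol, via dilithio dianion 2 (not isolated), via bis-silyl ether 3 (not isolated)
Conditions: n-BuLi (2.3 equiv), TMEDA, Et2O–hexane, 0 °C → rt; Me3SiCl (2.4 equiv), −78 °C → rt; 1 M H2SO4, THF, rt
Reagents that add atoms: chlorotrimethylsilane, C[Si](C)(C)Cl
Why: Alkoxide-directed allylic lithiation of the methallyl CH3 followed by C,O-bis-silylation is the standard entry to 2-(silylmethyl)allyl building blocks, and only the labile O–Si bond is hydrolysed in the mild acid work-up.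

Step 2
Reactants: 4 3-[(trimethylsilyl)methyl]but-3-en-1-ol
Product: 5 (4-iodo-2-methylidenebutyl)trimethylsilane
Conditions: I2, PPh3, imidazole, CH2Cl2, 0 °C, dark
Reagents that add atoms: iodine, II
Why: Appel-type iodination converts the primary alcohol by SN2 displacement under buffered conditions that spare the acid-sensitive allylsilane.

Step 3
Reactants: 6 (−)-menthone [(2S,5R)-2-isopropyl-5-methylcyclohexanone]
Product: 7 (2S,5R)-menthone N,N-dimethylhydrazone (NMe2 anti to the isopropyl-bearing carbon)
Conditions: Me2NNH2 (3 equiv), AcOH (cat.), MS 3 Å, EtOH, 60 °C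
Reagents that add atoms: N,N-dimethylhydrazine, CN(C)N
Why: Hydrazone condensation gives the isomer with NMe2 anti to the isopropyl-bearing carbon, C7 keeps its thermodynamically preferred equatorial isopropyl group (trans to CH3), and the product is set up for regio- and stereocontrolled azaenolate alkylation.

Step 4
Reactants: 7 menthone N,N-dimethylhydrazone; 5 (4-iodo-2-methylidenebutyl)trimethylsilane
Product: 9 N,N-dimethylhydrazone of (2R,3R,6S)-6-isopropyl-3-methyl-2-{3-[(trimethylsilyl)methyl]but-3-en-1-yl}cyclohexanone (side chain axial; cis to 3-CH3; trans to 6-iPr), via lithio azaenolate 8 (not isolated)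
Conditions: LDA (1.1 equiv), THF, 0 °C; 5, −78 °C → 0 °C
Reagents that add atoms: none
Why: Dimethylhydrazone (azaenolate) alkylation: deprotonation occurs at the only unhindered α-carbon (CH2) and the primary iodide is attacked along the stereoelectronically required axial trajectory of the chair with equatorial iPr and CH3, which, reinforced by A(1,3) strain to NMe2 in the product, sets C1 with the new chain trans to iPr and cis to the neighbouring CH3.

Step 5
Reactants: 9 alkylated hydrazone
Product: 10 (2R,3R,6S)-6-isopropyl-3-methyl-2-{3-[(trimethylsilyl)methyl]but-3-en-1-yl}cyclohexan-1-one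
Conditions: CuCl2, THF–pH 7 phosphate buffer, 0 °C → rt
Reagents that add atoms: water, O
Why: Copper(II)-assisted hydrazone hydrolysis at pH 7 frees the ketone without enolisation, so that the contra-thermodynamic axial side chain at C1 (and C7) is not epimerised and the allylsilane is not protodesilylated.

Step 6
Reactants: 10 allylsilane ketone
Product: 11 (1R,6R,7S,10R)-muurol-4(15)-en-6-ol [(1S,4R,4aR,8aR)-4-methyl-7-methylidene-1-isopropyl-octahydronaphthalen-8a-ol; cis-fused; 6-OH cis to H-1]
Conditions: TiCl4 (1.1 equiv), CH2Cl2, −78 °C; sat. aq. NaHCO3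
Reagents that add atoms: none
Why: Intramolecular Hosomi–Sakurai reaction (six-ring, SE2′): the axial chain can reach the activated C6=O only from its own (equatorial-attack) face, which gives the cis-fused decalol with 6-OH cis to H-1, and loss of silicon places the new double bond regiospecifically as the exocyclic C4=C15 methylene.

Step 7
Reactants: 11 decalol
Product: 13 (1R,7S,10R)-muurola-4(15),5-diene [(1S,4R,4aR)-4-methyl-7-methylidene-1-isopropyl-1,2,3,4,4a,5,6,7-octahydronaphthalene; H-1 cis to H-10 and trans to H-7], via sulfamate ester 12 (not isolated)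
Conditions: Burgess reagent (1.5 equiv), toluene, 60 °C
Reagents that add atoms: none
Why: Burgess dehydration (syn-Ei of the sulfamate): H-7 is anti-periplanar to the axial C6–O bond and so out of reach, and of the syn-disposed hydrogens the allylic C5–H, whose loss gives the conjugated 4(15),5-diene, is the most activated, while the neutral medium leaves C1 and the acid-labile diene untouched.

Step 8
Reactants: 14 isobutyryl chloride; 15 ethoxyacetylene
Product: 17 3-ethoxy-4,4-dimethylcyclobut-2-en-1-one, via dimethylketene 16 (not isolated)
Conditions: Et3N (1.2 equiv), Et2O, 0 °C → reflux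
Reagents that add atoms: none
Why: In situ dehydrochlorination to dimethylketene and its regiospecific [2+2] cycloaddition with the ynol ether (nucleophilic alkyne CH to the ketene carbonyl carbon) is the classical synthesis of 3-alkoxy-4,4-dialkylcyclobutenones.

Step 9
Reactants: 17 3-ethoxy-4,4-dimethylcyclobut-2-en-1-one
Product: 18 3-hydroxy-4,4-dimethylcyclobut-2-en-1-one (enol of 2,2-dimethylcyclobutane-1,3-dione)
Conditions: 2 M HCl, THF, rt
Reagents that add atoms: water, O
Why: Acid hydrolysis of the vinylogous ester by addition–elimination of water gives the cyclobutane-1,3-dione, which is stable as its strongly acidic enol and has a single nucleophilic CH for the next condensation.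

Step 10
Reactants: 18 3-hydroxy-4,4-dimethylcyclobut-2-en-1-one; 19 isobutyraldehyde; 13 muurola-4(15),5-diene
Product: 21 pyran-fused cyclobutenone [(3S,5R)-5-isopropyl-8,8-dimethyl-2-oxabicyclo[4.2.0]oct-1(6)-en-7-one spiro-joined at its C3 to C4 of the (1R,7S,10R)-muurol-5-ene unit], via alkylidene dione 20 (not isolated)
Conditions: 19 (2 equiv), ethylenediammonium diacetate (10 mol %), MS 4 Å, CH2Cl2, 0 °C, slow addition of 18; then 13, rt → 40 °C
Reagents that add atoms: none
Why: Proposed new method: Knoevenagel condensation at the only CH of 18 gives the alkylidene-1,3-dione 20, a 1-oxadiene of the kind used in the domino Knoevenagel/hetero-Diels–Alder reaction of five- and six-membered cyclic 1,3-diones and in the additions of alkylidene β-triketones to terpene methylene groups (closest known type; a four-membered 1,3-dione has not been used), and it should add with inverse electron demand to the C4=C15 bond of 13, which is the only unhindered alkene and, being part of an s-trans-locked diene, cannot react as a 4π partner; C15 (largest HOMO coefficient) binds the alkylidene carbon and O binds C4 (tertiary allylic cation character), in a strongly asynchronous or stepwise way because the exocyclic bonds of a four-ring splay apart, the driving force being the very well stabilised cyclobutenolate; attack on the face of ring A anti to the axial C7 isopropyl group, which makes the new C4–O bond pseudo-axial, sets C4 (S), and the endo placement of the C5=C6 vinyl unit with the isopropyl group of 20 outside sets C1′ (R, iPr cis to C5 on the pyran).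

Step 11
Reactants: 22 chloroacetaldehyde dimethyl acetal
Product: 24 1-methoxyprop-1-yne, via sodium methoxyacetylide 23 (not isolated)
Conditions: NaNH2 (3.2 equiv), liq. NH3, −33 °C; MeI (1.1 equiv), −33 °C; taken up in toluene, cold water wash, distilled
Reagents that add atoms: iodomethane, CI
Why: Threefold base treatment of the chloroacetal (two eliminations and one deprotonation) gives the alkoxyacetylide, whose C-methylation is the standard one-pot preparation of 1-alkoxy-1-alkynes.

Step 12
Reactants: 21 pyran-fused cyclobutenone; 24 1-methoxyprop-1-yne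
Product: 26 target CNP0194760.3, via vinylketene 25 (not isolated)
Conditions: 24 (5 equiv), BHT (cat.), toluene (0.5 M), sealed tube, 135 °C
Reagents that add atoms: none
Why: Proposed new method: at 135 °C the cyclobutenone of 21 opens by conrotatory 4π electrocyclic cleavage of its C(=O)–CMe2 bond to vinylketene 25, in which C=C=O and C(OR)=CMe2 are both exocyclic to the dihydropyran and hence locked s-cis, and 24 is taken up across the two termini in a polar, strongly asynchronous [4+2] cycloaddition: its nucleophilic carbon (C2, bearing CH3) attacks the ketene carbon in the plane of the C=O π* orbital while the enol-ether carbon CMe2, the most nucleophilic site of 25, closes on the developing, sterically slim sp-hybridised methoxyketenium carbon. The closest known reaction types are the Danheiser benzannulation (cyclobutenone → vinylketene + alkoxy- or silyloxyalkyne), the 6π closure of the 3-oxidodienylketenes formed from vinylketenes and lithium ynolates, which gives this same connectivity, and the nickel(0)-catalysed [4+2] union of cyclobutenones with alkynes. Only one ring is closed, the six-membered carbocycle, by an intermolecular [4+2] mode that forms C(=O)–C(CH3) and CMe2–C(OMe), while the temporary four-membered ring vanishes and its strain pays for the bond to the quaternary carbon. No stereocentre is formed and C1, C4, C7, C10 and C1′ are spectators, so nothing has to be controlled there. Regioselectivity follows from matched polarity (ketene C δ+ with alkyne C2 δ−; CMe2 δ− with alkyne C1 δ+) and puts the methyl ether on the oxygen next to CMe2, the hindered position that O-methylation of the parent enol could not be relied on to reach. Periselectivity for closure at CMe2 (six-ring) over closure at the ketene α-carbon (four-ring, the entry to the benzannulation cascade that would transpose C=O and OMe) is what the step needs; it is secured by the s-cis lock, by the twist that the inside methyl group imposes, which turns the donor lobe of CMe2 towards the in-plane acceptor lobe of the ketene carbon as in the reverse ring closure, and by the fact that α-closure would have to build a spiro quaternary carbon between CH(iPr) and C(OR)=CMe2, and 24 has no β-hydrogen and so cannot fragment by retro-ene reaction at this temperature.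

Compound list
1 | 3-methylbut-3-en-1-ol | CC(=C)CCO | starting material
2 | dilithio dianion of 1 | [Li]CC(=C)CCO[Li] | intermediate
3 | trimethyl{2-methylidene-4-[(trimethylsilyl)oxy]butyl}silane | C[Si](C)(C)CC(=C)CCO[Si](C)(C)C | intermediate
4 | 3-[(trimethylsilyl)methyl]but-3-en-1-ol | C[Si](C)(C)CC(=C)CCO | intermediate
5 | (4-iodo-2-methylidenebutyl)trimethylsilane | C[Si](C)(C)CC(=C)CCI | intermediate
6 | (−)-menthone, (2S,5R) | O=C1[C@H](C(C)C)CC[C@@H](C)C1 | starting material
7 | (2S,5R)-menthone N,N-dimethylhydrazone | CN(C)/N=C1/[C@H](C(C)C)CC[C@@H](C)C1 | intermediate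
8 | lithio azaenolate of 7 | CN(C)N([Li])C1=C[C@H](C)CC[C@H]1C(C)C | intermediate
9 | N,N-dimethylhydrazone of ketone 10 | CN(C)/N=C1/[C@H](C(C)C)CC[C@@H](C)[C@H]1CCC(=C)C[Si](C)(C)C | intermediate
10 | (2R,3R,6S)-6-isopropyl-3-methyl-2-{3-[(trimethylsilyl)methyl]but-3-en-1-yl}cyclohexan-1-one | O=C1[C@H](C(C)C)CC[C@@H](C)[C@H]1CCC(=C)C[Si](C)(C)C | intermediate
11 | (1R,6R,7S,10R)-muurol-4(15)-en-6-ol | C=C1CC[C@@H]2[C@H](C)CC[C@@H](C(C)C)[C@]2(O)C1 | intermediate
12 | triethylammonium sulfamate ester of 11 | C=C1CC[C@@H]2[C@H](C)CC[C@@H](C(C)C)[C@]2(OS(=O)(=O)[N-]C(=O)OC)C1.CC[NH+](CC)CC | intermediate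
13 | (1R,7S,10R)-muurola-4(15),5-diene | C=C1C=C2[C@H](C(C)C)CC[C@@H](C)[C@H]2CC1 | intermediate
14 | isobutyryl chloride | CC(C)C(=O)Cl | starting material
15 | ethoxyacetylene | CCOC#C | starting material
16 | dimethylketene | CC(C)=C=O | intermediate
17 | 3-ethoxy-4,4-dimethylcyclobut-2-en-1-one | CCOC1=CC(=O)C1(C)C | intermediate
18 | 3-hydroxy-4,4-dimethylcyclobut-2-en-1-one | OC1=CC(=O)C1(C)C | intermediate
19 | isobutyraldehyde | CC(C)C=O | starting material
20 | 2,2-dimethyl-4-(2-methylpropylidene)cyclobutane-1,3-dione | CC(C)C=C1C(=O)C(C)(C)C1=O | intermediate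
21 | pyran-fused cyclobutenone (C4 S, C1′ R) | O=C1C2=C(O[C@]3(C=C4[C@H](C(C)C)CC[C@@H](C)[C@H]4CC3)C[C@@H]2C(C)C)C1(C)C | intermediate
22 | chloroacetaldehyde dimethyl acetal | COC(CCl)OC | starting material
23 | sodium methoxyacetylide | COC#[C-].[Na+] | intermediate
24 | 1-methoxyprop-1-yne | COC#CC | intermediate
25 | vinylketene (3-carbonylmethylidene-2-isopropylidene-tetrahydropyran) | CC(C)=C1O[C@]2(C=C3[C@H](C(C)C)CC[C@@H](C)[C@H]3CC2)C[C@H](C(C)C)C1=C=O | intermediate
26 | CNP0194760.3 | COC1=C(C)C(=O)C2=C(O[C@]3(C=C4[C@H](C(C)C)CC[C@@H](C)[C@H]4CC3)C[C@@H]2C(C)C)C1(C)C | target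

Total step count: 12. Longest linear sequence: 8 steps (1 → 2 → 4 → 5 → 6 → 7 → 10 → 12).

Steps most likely to fail

Step 12 (labelled). Three processes could compete with the intended capture of 25.
- The dipolar adduct may close at the ketene α-carbon to a four-membered ring. The 4π opening and 6π closure that follow would exchange the positions of C=O and OMe.
- A 1,5-hydrogen shift may carry a hydrogen from the inside methyl group to the ketene carbon.
- Simple re-closure to 21 may outrun capture.

Fallback (known chemistry, sets out from 21, returns at 26): the α-closure cascade is used on purpose. 1-Propynyllithium is oxidised with lithium tert-butyl peroxide, and the ynolate is O-silylated with TIPSOTf to triisopropyl(prop-1-yn-1-yloxy)silane F1. Heating 21 with it is a Danheiser benzannulation with a silyloxyalkyne. Vinylketene 25 and the alkyne give the spiro-cyclobutenone F2 by [2+2] cycloaddition, 4π opening gives the dienylketene F3, and 6π closure onto CMe2 gives the 3-silyloxy-2,6,6-trimethylcyclohexa-2,4-dienone F4. In F4 the two ring oxygens are differentiated: the free C=O lies next to CMe2 and the silyl ether lies next to the pyran carbon. Methyl triflate with 2,6-di-tert-butylpyridine at low temperature O-methylates the only free carbonyl oxygen to the trioxygen-stabilised cyclohexadienyl cation F5. Fluoride (TBAT) then removes the silyl group, which unveils the C=O next to the pyran carbon and gives 26.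

Step 10 (labelled). Several processes could go wrong.
- The wide bite of an oxadiene on a four-membered ring may slow the cycloaddition.
- A stepwise addition may end in proton loss (ene-type outcome).
- A second molecule of 18 may add to 20 in a Michael fashion.
- The acidic enol may isomerise 13.
- Facial or endo selectivity may be poor.

Fallback (known chemistry, sets out from 13 and 19, returns at 25): methyl 4-methyl-3-oxopentanoate and 19 are condensed (piperidine/AcOH, Knoevenagel) to methyl 2-isobutyryl-4-methylpent-2-enoate F6, an acyclic 1-oxadiene of the classical type. It is added to 13 through its ketone C=O in a thermal or Yb(fod)3-catalysed inverse-demand hetero-Diels–Alder reaction, which gives the dihydropyran methyl ester F7 by the same face and endo arguments. KOSiMe3 cleaves the ester to the dihydropyran carboxylic acid F8. 1-Chloro-N,N,2-trimethylpropenylamine converts it under neutral conditions into the acid chloride F9. 1,4-Dehydrochlorination with Et3N (loss of the isopropyl methine hydrogen) in hot toluene, in the presence of 24, generates 25 directly.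

Step 7. An ionised (E1-like) sulfamate may lose H-7 or H-1 instead of H-5, or the exocyclic double bond may migrate into the ring.

Fallback (sets out from 11, returns at 13): ozonolysis (O3; Me2S) of the exocyclic methylene gives the β-hydroxy ketone F10. Mesylation with Et3N triggers an E1cB elimination that can only run towards C5 and gives the octalone F11 without touching C1. Wittig methylenation (Ph3P=CH2, −78 °C → rt) then restores C15.

Further compounds
F1 | step 12 | triisopropyl(prop-1-yn-1-yloxy)silane | CC#CO[Si](C(C)C)(C(C)C)C(C)C
F2 | step 12 | spiro-cyclobutenone ([2+2] adduct of 25 and F1; new spiro carbon of no consequence) | CC(C)=C1O[C@]2(C=C3[C@H](C(C)C)CC[C@@H](C)[C@H]3CC2)C[C@H](C(C)C)C14C(=O)C(C)=C4O[Si](C(C)C)(C(C)C)C(C)C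
F3 | step 12 | dienylketene | O=C=C(C)/C(O[Si](C(C)C)(C(C)C)C(C)C)=C1\C(=C(C)C)O[C@]2(C=C3[C@H](C(C)C)CC[C@@H](C)[C@H]3CC2)C[C@@H]1C(C)C
F4 | step 12 | 3-silyloxy-2,6,6-trimethylcyclohexa-2,4-dienone fused to the spiro-pyran | O=C1C(C)=C(O[Si](C(C)C)(C(C)C)C(C)C)C2=C(O[C@]3(C=C4[C@H](C(C)C)CC[C@@H](C)[C@H]4CC3)C[C@@H]2C(C)C)C1(C)C
F5 | step 12 | O-methylated cyclohexadienyl cation triflate | COC1=C(C)C(=[O+][Si](C(C)C)(C(C)C)C(C)C)C2=C(O[C@]3(C=C4[C@H](C(C)C)CC[C@@H](C)[C@H]4CC3)C[C@@H]2C(C)C)C1(C)C.[O-]S(=O)(=O)C(F)(F)F
F6 | step 10 | methyl 2-isobutyryl-4-methylpent-2-enoate (E/Z) | COC(=O)C(=CC(C)C)C(=O)C(C)C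
F7 | step 10 | dihydropyran methyl ester | COC(=O)C1=C(C(C)C)O[C@]2(C=C3[C@H](C(C)C)CC[C@@H](C)[C@H]3CC2)C[C@@H]1C(C)C
F8 | step 10 | dihydropyran carboxylic acid | OC(=O)C1=C(C(C)C)O[C@]2(C=C3[C@H](C(C)C)CC[C@@H](C)[C@H]3CC2)C[C@@H]1C(C)C
F9 | step 10 | dihydropyran acid chloride | ClC(=O)C1=C(C(C)C)O[C@]2(C=C3[C@H](C(C)C)CC[C@@H](C)[C@H]3CC2)C[C@@H]1C(C)C
F10 | step 7 | (1R,6R,7S,10R)-6-hydroxy-15-normuurolan-4-one | O=C1CC[C@@H]2[C@H](C)CC[C@@H](C(C)C)[C@]2(O)C1
F11 | step 7 | (1R,7S,10R)-15-normuurol-5-en-4-one | O=C1C=C2[C@H](C(C)C)CC[C@@H](C)[C@H]2CC1
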